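The 1,2-dioxane is read as the four-carbon unit C3–C4–C5–C6 closed by O1–O2, with C6 at the ketone level. Removing the O–O unit and joining C3 to C6 reveals a tertiary cyclobutanol. In the key step cobalt(II) and O2 turn this cyclobutanol into its alkoxy radical. Strain-driven scission of the C3–C6 bond, capture of triplet oxygen and closure of the hydroperoxide on the C6 ketone take the four-membered carbocycle to the six-membered peroxide in one operation, from any cyclobutanol diastereomer. C6 is then set by anomeric equilibration, C3 by resolution as a (−)-menthyl peroxyketal. The precursor comes from a samarium diiodide 4-exo ketyl–enoate cyclisation; the enyne arrives by Sonogashira coupling.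

Key step: step 6

Remark: compounds 9, 10 and 11 are racemic. Compound 9 is drawn as one enantiomer of the anti (1R*,2S*) pair. Compounds 10 and 11 are drawn without configuration, because C3 is racemic and C6 of 11 is a mobile hemiketal centre.

Step 1
Reactants: 1 hex-5-ynoic acid; 2 N,O-dimethylhydroxylamine hydrochloride
Product: 3 N-methoxy-N-methylhex-5-ynamide
Conditions: EDC·HCl, N-methylmorpholine, CH2Cl2, 0 °C to rt
Reagents that add atoms: none
Why: Carbodiimide amide coupling should give the Weinreb amide, whose chelating N-methoxy group will stop the next addition at the ketone stage; no stereocentre is involved.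

Step 2
Reactants: 3 N-methoxy-N-methylhex-5-ynamide; 4 but-3-en-1-ylmagnesium bromide
Product: 5 dec-1-en-9-yn-5-one
Conditions: 4 (2.3 equiv), THF, 0 °C to rt; aq NH4Cl
Reagents that add atoms: none
Why: Weinreb ketone synthesis, in which the first equivalent of Grignard reagent only deprotonates the alkyne, the second adds to the amide, and the N,O-chelated tetrahedral intermediate should survive until the quench so that no tertiary alcohol forms.

Step 3
Reactants: 5 dec-1-en-9-yn-5-one
Product: 6 4-oxonon-8-ynal
Conditions: O3, CH2Cl2, −78 °C, Sudan Red 7B as end-point indicator; then Me2S, −78 °C to rt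
Reagents that add atoms: ozone, [O-][O+]=O
Why: Ozonolysis with reductive work-up, in which the monosubstituted alkene should be consumed far faster than the terminal alkyne and the dye marks the end point.

Step 4
Reactants: 6 4-oxonon-8-ynal; 7 methyl (triphenylphosphoranylidene)acetate
Product: 8 methyl (2E)-6-oxoundec-2-en-10-ynoate
Conditions: CH2Cl2, rt
Reagents that add atoms: none
Why: Wittig olefination with a stabilised ylide, which should attack only the aldehyde, leave the ketone alone and give the E-enoate.

Step 5
Reactants: 8 methyl (2E)-6-oxoundec-2-en-10-ynoate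
Product: 9 methyl 2-[(1R*,2S*)-2-hydroxy-2-(pent-4-yn-1-yl)cyclobutyl]acetate (racemic, OH anti to CH2CO2Me)
Conditions: SmI2 (2.5 equiv), THF/MeOH (4:1), 0 °C
Reagents that add atoms: none
Why: Samarium diiodide ketyl–olefin cyclisation (4-exo-trig), in which the samarium ketyl adds to the β-carbon of the polarity-matched enoate, the ester-stabilised radical is reduced and protonated by methanol, the anti arrangement expected for this substrate class prevents lactonisation, and the unactivated alkyne should not compete without an HMPA-type additive.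

Step 6
Reactants: 9 methyl 2-[(1R*,2S*)-2-hydroxy-2-(pent-4-yn-1-yl)cyclobutyl]acetate
Product: 11 methyl 2-[6-hydroxy-6-(pent-4-yn-1-yl)-1,2-dioxan-3-yl]acetate (racemic), via hydroperoxy ketone 10 (not isolated)
Conditions: Co(acac)2 (20 mol %), O2 (1 atm), toluene, 40 °C
Reagents that add atoms: dioxygen, O=O
Why: Cobalt(II) and O2 should give a cobalt(III) alkoxide of the tertiary cyclobutanol whose homolysis releases the alkoxy radical, and relief of about 26 kcal/mol of ring strain drives β-scission of the ring bond between the carbinol carbon (future C6) and the substituted carbon (future C3). The secondary γ-keto radical is captured by triplet O2 at close to the diffusion limit, and the peroxyl radical is turned over by cobalt and alcohol exchange to hydroperoxide 10 while the chain carrier is regenerated. The closest known reaction type is the cobalt- or manganese-acetylacetonate-catalysed aerobic ring expansion of cyclobutanols to 1,2-dioxan-3-ols and of cyclopropanols to 1,2-dioxolan-3-ols. The only ring closure is the reversible 6-exo-trig addition of the OOH group of 10 to the C6 ketone. C3 arises from a planar radical without control and is racemic (resolved in step 7), C6 is a labile hemiketal centre fixed later under anomeric control, and both stereocentres of 9 are erased, so any diastereomer of 9 converges on 11. The step needs regioselective scission, secured because the C3 side gives a secondary radical whereas the C5 side would give a primary one and loss of the pentynyl chain releases no strain; it also needs the alkyne, ester and propargylic C–H bonds to stay untouched, secured by the speed of O2 capture and by the closed hemiketal form that shields the hydroperoxide from cobalt.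

Step 7
Reactants: 11 methyl 2-[6-hydroxy-6-(pent-4-yn-1-yl)-1,2-dioxan-3-yl]acetate; 12 (−)-menthol, (1R,2S,5R)-5-methyl-2-(propan-2-yl)cyclohexan-1-ol
Product: 13 methyl 2-[(3S,6R)-6-{[(1R,2S,5R)-5-methyl-2-(propan-2-yl)cyclohexyl]oxy}-6-(pent-4-yn-1-yl)-1,2-dioxan-3-yl]acetate
Conditions: 12 (3 equiv), CSA (10 mol %), 4 Å MS, CH2Cl2, rt; separation of the two diastereomers on silica gel
Reagents that add atoms: none
Why: Acid-catalysed peroxyketalisation through the C6 peroxycarbenium ion should give for each C3 enantiomer only the anomerically favoured ketal (alkoxy axial, both carbon chains equatorial), so the racemate becomes two diastereomers whose separation is a classical resolution that delivers C3 as S and C6 as R.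

Step 8
Reactants: 14 dec-9-yn-1-ol
Product: 16 10-(trimethylsilyl)dec-9-yn-1-ol, via bis-silylated alkynol 15 (not isolated)
Conditions: n-BuLi (2.2 equiv), THF, −78 °C; TMSCl (2.5 equiv), −78 °C to rt; then 1 M HCl, rt
Reagents that add atoms: chlorotrimethylsilane, C[Si](C)(C)Cl
Why: Double deprotonation, C- and O-silylation and selective acidic cleavage of the labile O–Si bond should mask the terminal alkyne so that it cannot enter the later Sonogashira coupling.

Step 9
Reactants: 16 10-(trimethylsilyl)dec-9-yn-1-ol
Product: 17 10-(trimethylsilyl)dec-9-ynal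
Conditions: TEMPO (10 mol %), PhI(OAc)2, CH2Cl2, rt
Reagents that add atoms: none
Why: Oxoammonium (TEMPO) oxidation of a primary alcohol should stop at the aldehyde and leave the silylalkyne alone.

Step 10
Reactants: 17 10-(trimethylsilyl)dec-9-ynal
Product: 18 [(10E)-11-iodoundec-10-en-1-yn-1-yl]trimethylsilane
Conditions: CrCl2, CHI3, THF/1,4-dioxane, 0 °C to rt
Reagents that add atoms: iodoform, IC(I)I
Why: Takai olefination, in which the gem-dichromium species from iodoform adds to the aldehyde and elimination should give the E-alkenyl iodide.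

Step 11
Reactants: 13 menthyl peroxyketal alkyne; 18 [(10E)-11-iodoundec-10-en-1-yn-1-yl]trimethylsilane
Product: 19 methyl 2-[(3S,6R)-6-{[(1R,2S,5R)-5-methyl-2-(propan-2-yl)cyclohexyl]oxy}-6-[(6E)-16-(trimethylsilyl)hexadec-6-ene-4,15-diyn-1-yl]-1,2-dioxan-3-yl]acetate
Conditions: PdCl2(PPh3)2 (5 mol %), CuI (10 mol %), Et3N, THF, rt, degassed
Reagents that add atoms: none
Why: Sonogashira coupling of a terminal alkyne with an alkenyl iodide should proceed at room temperature with retention of the E geometry, under conditions that dialkyl peroxides and peroxyketals are known to tolerate.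

Step 12
Reactants: 19 coupled menthyl peroxyketal
Product: 21 methyl 2-{(3S,6R)-6-[(6E)-hexadec-6-ene-4,15-diyn-1-yl]-6-methoxy-1,2-dioxan-3-yl}acetate, via silylated methoxy ketal 20 (not isolated)
Conditions: TsOH·H2O (10 mol %), MeOH, rt; then K2CO3 (0.5 equiv), 0 °C
Reagents that add atoms: methanol, CO
Why: Acid-catalysed transketalisation in methanol should replace menthol through the C6 peroxycarbenium ion and, under anomeric control relayed from the fixed C3 centre, return the axial methoxy group (6R), after which carbonate-catalysed methanolysis removes the alkynyl silane; running acid before base keeps any base-induced C3 epimer a separable diastereomer.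

Compound list
1 | hex-5-ynoic acid | C#CCCCC(=O)O | starting material
2 | N,O-dimethylhydroxylamine hydrochloride | CNOC.Cl | starting material
3 | N-methoxy-N-methylhex-5-ynamide | C#CCCCC(=O)N(C)OC | intermediate
4 | but-3-en-1-ylmagnesium bromide | C=CCC[Mg]Br | starting material
5 | dec-1-en-9-yn-5-one | C=CCCC(=O)CCCC#C | intermediate
6 | 4-oxonon-8-ynal | O=CCCC(=O)CCCC#C | intermediate
7 | methyl (triphenylphosphoranylidene)acetate | COC(=O)C=P(c1ccccc1)(c1ccccc1)c1ccccc1 | starting material
8 | methyl (2E)-6-oxoundec-2-en-10-ynoate | C#CCCCC(=O)CC/C=C/C(=O)OC | intermediate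
9 | methyl 2-[(1R*,2S*)-2-hydroxy-2-(pent-4-yn-1-yl)cyclobutyl]acetate (racemic, one enantiomer drawn) | C#CCCC[C@]1(O)CC[C@@H]1CC(=O)OC | intermediate
10 | methyl 3-hydroperoxy-6-oxoundec-10-ynoate (racemic, not isolated) | C#CCCCC(=O)CCC(OO)CC(=O)OC | intermediate
11 | methyl 2-[6-hydroxy-6-(pent-4-yn-1-yl)-1,2-dioxan-3-yl]acetate (racemic, mobile hemiketal) | C#CCCCC1(O)CCC(CC(=O)OC)OO1 | intermediate
12 | (−)-menthol, (1R,2S,5R) | C[C@@H]1CC[C@H]([C@@H](C1)O)C(C)C | starting material
13 | methyl 2-[(3S,6R)-6-{[(1R,2S,5R)-5-methyl-2-(propan-2-yl)cyclohexyl]oxy}-6-(pent-4-yn-1-yl)-1,2-dioxan-3-yl]acetate | C#CCCC[C@]1(O[C@@H]2C[C@H](C)CC[C@H]2C(C)C)CC[C@@H](CC(=O)OC)OO1 | intermediate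
14 | dec-9-yn-1-ol | C#CCCCCCCCCO | starting material
15 | trimethyl{[10-(trimethylsilyl)dec-9-yn-1-yl]oxy}silane (not isolated) | C[Si](C)(C)C#CCCCCCCCCO[Si](C)(C)C | intermediate
16 | 10-(trimethylsilyl)dec-9-yn-1-ol | C[Si](C)(C)C#CCCCCCCCCO | intermediate
17 | 10-(trimethylsilyl)dec-9-ynal | C[Si](C)(C)C#CCCCCCCCC=O | intermediate
18 | [(10E)-11-iodoundec-10-en-1-yn-1-yl]trimethylsilane | C[Si](C)(C)C#CCCCCCCC/C=C/I | intermediate
19 | methyl 2-[(3S,6R)-6-{[(1R,2S,5R)-5-methyl-2-(propan-2-yl)cyclohexyl]oxy}-6-[(6E)-16-(trimethylsilyl)hexadec-6-ene-4,15-diyn-1-yl]-1,2-dioxan-3-yl]acetate | C[Si](C)(C)C#CCCCCCCC/C=C/C#CCCC[C@]1(O[C@@H]2C[C@H](C)CC[C@H]2C(C)C)CC[C@@H](CC(=O)OC)OO1 | intermediate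
20 | methyl 2-[(3S,6R)-6-methoxy-6-[(6E)-16-(trimethylsilyl)hexadec-6-ene-4,15-diyn-1-yl]-1,2-dioxan-3-yl]acetate (not isolated) | C[Si](C)(C)C#CCCCCCCC/C=C/C#CCCC[C@]1(OC)CC[C@@H](CC(=O)OC)OO1 | intermediate
21 | methyl 2-{(3S,6R)-6-[(6E)-hexadec-6-ene-4,15-diyn-1-yl]-6-methoxy-1,2-dioxan-3-yl}acetate | C#CCCCCCCC/C=C/C#CCCC[C@]1(OC)CC[C@@H](CC(=O)OC)OO1 | target

Total step count: 12. Longest linear sequence: 9 steps (steps 1–7, 11 and 12).

Steps most likely to fail

**Step 6.**
- Risk: formation of the hindered tertiary cobalt alkoxide may be slow. Cobalt-induced breakdown of the hydroperoxide may outrun chain transfer, and peroxyl radicals may start autoxidation at the propargylic position.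
- Fallback: it sets out from 8 and returns at 13. The peroxide ring would then be closed directly by polar chemistry instead of through the strained ring.
- Route: urea–hydrogen peroxide and catalytic Sc(OTf)3 in methanol should convert the ketone of 8 into methyl (2E)-6-hydroperoxy-6-methoxyundec-2-en-10-ynoate F1. Diethylamine in 2,2,2-trifluoroethanol should trigger the intramolecular 6-exo-trig peroxy-Michael addition to racemic methyl 2-[6-methoxy-6-(pent-4-yn-1-yl)-1,2-dioxan-3-yl]acetate F2. Exchange of the methoxy group for 12 (CSA, 5 Å MS, CH2Cl2), followed by separation of the diastereomers, leads to 13.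

**Step 7.**
- Risk: the two menthyl ketals may be discriminated too poorly on silica gel, so the resolution stalls at a mixture.
- Fallback: it sets out from 11, taken through the ketalisation of step 7 without separation, and returns at 13. Physical separation is replaced by enzymatic differentiation.
- Route: a lipase or esterase (pH 7 buffer, co-solvent, rt) is expected to hydrolyse the methyl ester of only one diastereomer, so that acid and ester can be parted by extraction. If the unwanted isomer is hydrolysed, 13 is recovered unchanged. If the wanted one is hydrolysed, 2-[(3S,6R)-6-{[(1R,2S,5R)-5-methyl-2-(propan-2-yl)cyclohexyl]oxy}-6-(pent-4-yn-1-yl)-1,2-dioxan-3-yl]acetic acid F3 is collected and re-methylated with TMSCHN2 to 13.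

**Step 5.**
- Risk: the samarium ketyl may be diverted by 5-exo-dig attack on the tethered alkyne or by plain reduction of the ketone. Conjugate reduction followed by aldol closure to a five-membered ring is a further diversion.
- Fallback: it sets out from Grignard reagent 4 and returns at 9. It keeps the competing π-system out of the electron-transfer step by carrying the alkyne as a masked aldehyde.
- Route to the acetal cyclobutanol:
  - Reagent 4 is added to N,5,5-trimethoxy-N-methylpentanamide F4, made from commercial methyl 5,5-dimethoxypentanoate with MeNHOMe·HCl and i-PrMgCl. This gives 9,9-dimethoxynon-1-en-5-one F5.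
  - Ozonolysis as in step 3 gives 8,8-dimethoxy-4-oxooctanal F6.
  - Wittig reaction with 7 as in step 4 gives methyl (2E)-10,10-dimethoxy-6-oxodec-2-enoate F7.
  - SmI2 in THF/MeOH closes methyl 2-[(1R*,2S*)-2-(4,4-dimethoxybutyl)-2-hydroxycyclobutyl]acetate F8.
- Unmasking: PPTS in wet acetone frees methyl 2-[(1R*,2S*)-2-hydroxy-2-(4-oxobutyl)cyclobutyl]acetate F9. Ohira–Bestmann homologation (dimethyl (1-diazo-2-oxopropyl)phosphonate, K2CO3, MeOH) then converts the aldehyde into the terminal alkyne of 9.

Further compounds
F1 | step 6 | methyl (2E)-6-hydroperoxy-6-methoxyundec-2-en-10-ynoate (racemic) | C#CCCCC(OC)(OO)CC/C=C/C(=O)OC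
F2 | step 6 | methyl 2-[6-methoxy-6-(pent-4-yn-1-yl)-1,2-dioxan-3-yl]acetate (racemic) | C#CCCCC1(OC)CCC(CC(=O)OC)OO1
F3 | step 7 | 2-[(3S,6R)-6-{[(1R,2S,5R)-5-methyl-2-(propan-2-yl)cyclohexyl]oxy}-6-(pent-4-yn-1-yl)-1,2-dioxan-3-yl]acetic acid | C#CCCC[C@]1(O[C@@H]2C[C@H](C)CC[C@H]2C(C)C)CC[C@@H](CC(=O)O)OO1
F4 | step 5 | N,5,5-trimethoxy-N-methylpentanamide | COC(CCCC(=O)N(C)OC)OC
F5 | step 5 | 9,9-dimethoxynon-1-en-5-one | C=CCCC(=O)CCCC(OC)OC
F6 | step 5 | 8,8-dimethoxy-4-oxooctanal | O=CCCC(=O)CCCC(OC)OC
F7 | step 5 | methyl (2E)-10,10-dimethoxy-6-oxodec-2-enoate | COC(=O)/C=C/CCC(=O)CCCC(OC)OC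
F8 | step 5 | methyl 2-[(1R*,2S*)-2-(4,4-dimethoxybutyl)-2-hydroxycyclobutyl]acetate (racemic, one enantiomer drawn) | COC(CCC[C@]1(O)CC[C@@H]1CC(=O)OC)OC
F9 | step 5 | methyl 2-[(1R*,2S*)-2-hydroxy-2-(4-oxobutyl)cyclobutyl]acetate (racemic, one enantiomer drawn) | O=CCCC[C@]1(O)CC[C@@H]1CC(=O)OC
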